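**Strategy**

The route rests on cutting the C2–C3 bond of the flavanone pyranone ring (O1, C2, C3, C4, C4a, C8a). C2 carries O1 and the 4-hydroxyphenyl ring B, so it is in effect a 4-oxybenzyl ether carbon: in the precursor, ring B and C2 are simply a 4-(benzyloxy)benzyl protecting group on the ring-A oxygen, and C3 is a diazo carbon held between the C4 ketone and C8'' of a finished, protected apigenin unit. A chiral dirhodium carboxylate converts this α-aryl-α-diazoketone into a carbenoid that inserts into the benzylic ether C–H, closing the ring at carbon, setting C2 and, after epimerisation of C3, the trans pair. Desilylation, sulfation at O7'' and hydrogenolysis finish.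

Key step: step 10

Assumption on the chemistry: the sense of induction of Rh2(S-PTTL)4 on this substrate is taken to favour 2R; should a first run show the 2S series, the mirror-image catalyst Rh2(R-PTTL)4 is used and nothing else changes.
Remark: the sulfate monoesters 17 and 18 are drawn as free hydrogen sulfates. Compound 17 is handled as its sodium salt (NaHCO3 work-up, pyridine removed by co-evaporation), so that no amine that could slow the hydrogenolysis of the benzyl ethers is carried into step 13. Rotation about the C3–C8'' bond is hindered but is not treated as a stereogenic element.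

**Route**

Step 1
Reactants: 1 2,4,6-trihydroxyacetophenone; 2 4-(benzyloxy)benzyl chloride (1.0 equiv)
Product: 3 1-(4-{[4-(benzyloxy)phenyl]methoxy}-2,6-dihydroxyphenyl)ethan-1-one
Conditions: CsHCO3 (1.2 equiv), MeCN, 60 °C, slow addition of 2
Reagents that add atoms: none
Why: Williamson ether synthesis under bicarbonate control; only the 4-OH, para to the acetyl group and the most acidic of the three, is ionised while both ortho hydroxyls stay hydrogen-bonded, so one equivalent of 2 should give the 4-mono ether, and the absence of excess electrophile keeps C-benzylation of the phloroglucinol ring down.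

Step 2
Reactants: 3 the 4-mono ether; 2 4-(benzyloxy)benzyl chloride (1.05 equiv)
Product: 4 1-(2,4-bis{[4-(benzyloxy)phenyl]methoxy}-6-hydroxyphenyl)ethan-1-one
Conditions: K2CO3 (1.1 equiv), acetone, reflux
Reagents that add atoms: none
Why: Williamson ether synthesis; the two ortho hydroxyls of 3 are equivalent and the carbonyl can chelate only one at a time, so carbonate in acetone should alkylate one and leave the other locked in the hydrogen bond, the usual stopping point for phloroacetophenone ethers.

Step 3
Reactants: 4 the 2,4-bis ether; 2 4-(benzyloxy)benzyl chloride (1.3 equiv)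
Product: 5 1-[2,4,6-tris({[4-(benzyloxy)phenyl]methoxy})phenyl]ethan-1-one
Conditions: K2CO3 (2 equiv), KI (cat.), DMF, 70 °C
Reagents that add atoms: none
Why: Williamson ether synthesis on the chelated hydroxyl, which needs the dissociating solvent, heat and iodide catalysis, and which makes the two ortho ethers of the ketone identical.

Step 4
Reactants: 1 2,4,6-trihydroxyacetophenone; 6 4-(benzyloxy)benzoyl chloride
Product: 8 2-[4-(benzyloxy)phenyl]-5,7-dihydroxy-4H-chromen-4-one (4'-O-benzylapigenin), via β-diketone 7 (not isolated)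
Conditions: LiN(SiMe3)2 (5 equiv), THF, −78 → −10 °C; 6, −78 °C → rt; aq. HCl; then AcOH, H2SO4 (0.5 vol%), 95 °C
Reagents that add atoms: none
Why: The lithium polyanion of 1 should be aroylated at the enolate carbon (Claisen-type acylation, the one-flask equivalent of a Baker–Venkataraman sequence), and acid cyclodehydration of the β-diketone closes the pyranone at oxygen while the benzyl ether tolerates the dilute acid.

Step 5
Reactants: 8 4'-O-benzylapigenin
Product: 9 2-[4-(benzyloxy)phenyl]-5-hydroxy-7-(triisopropylsilyloxy)-4H-chromen-4-one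
Conditions: iPr3SiCl (1.1 equiv), imidazole, DMF, 0 °C → rt
Reagents that add atoms: triisopropylsilyl chloride, CC(C)[Si](Cl)(C(C)C)C(C)C
Why: Selective O-silylation; only the acidic, non-chelated 7-OH should react because 5-OH is locked in a hydrogen bond to the C4 carbonyl, and this marks O7 as the later sulfation site.

Step 6
Reactants: 9 the 7-O-silyl flavone
Product: 10 5-(benzyloxy)-2-[4-(benzyloxy)phenyl]-7-(triisopropylsilyloxy)-4H-chromen-4-one
Conditions: BnBr (3 equiv), Ag2O (1.5 equiv), DMF, rt, dark
Reagents that add atoms: benzyl bromide, BrCc1ccccc1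
Why: Silver-oxide-mediated (Purdie-type) O-benzylation should alkylate the chelated 5-OH without the carbonate or hydride base that would strip the aryl silyl ether, and it turns ring D into a 5,7-diether so that iodination goes to C8.

Step 7
Reactants: 10 the 5-O-benzyl-7-O-silyl flavone
Product: 11 5-(benzyloxy)-2-[4-(benzyloxy)phenyl]-8-iodo-7-(triisopropylsilyloxy)-4H-chromen-4-one
Conditions: N-iodosuccinimide (1.1 equiv), CF3CO2H (cat.), MeCN, 0 °C → rt
Reagents that add atoms: N-iodosuccinimide, O=C1CCC(=O)N1I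
Why: Electrophilic aromatic iodination; in 5,7-dioxygenated flavone ethers C8 (para to O5, ortho to O1) is the established site, and C6 is additionally shielded between the benzyloxy and the bulky silyloxy group.

Step 8
Reactants: 5 the tris-ether methyl ketone; 11 the 8-iodoflavone
Product: 12 5-(benzyloxy)-2-[4-(benzyloxy)phenyl]-8-{2-oxo-2-[2,4,6-tris({[4-(benzyloxy)phenyl]methoxy})phenyl]ethyl}-7-(triisopropylsilyloxy)-4H-chromen-4-one
Conditions: Pd2(dba)3 (2.5 mol%), XPhos (6 mol%), K3PO4 (2.5 equiv), toluene, 90 °C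
Reagents that add atoms: none
Why: Palladium-catalysed ketone α-arylation (Buchwald–Hartwig type) through oxidative addition of zerovalent palladium into C8–I and reductive elimination from the aryl palladium enolate; the methyl ketone should stop at mono-arylation because the product enolate is too hindered, and K3PO4 spares the silyl ether and the flavone.

Step 9
Reactants: 12 the deoxybenzoin
Product: 13 5-(benzyloxy)-2-[4-(benzyloxy)phenyl]-8-{1-diazo-2-oxo-2-[2,4,6-tris({[4-(benzyloxy)phenyl]methoxy})phenyl]ethyl}-7-(triisopropylsilyloxy)-4H-chromen-4-one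
Conditions: 4-acetamidobenzenesulfonyl azide (1.5 equiv), DBU (1.5 equiv), MeCN, 0 °C → rt
Reagents that add atoms: 4-acetamidobenzenesulfonyl azide, CC(=O)Nc1ccc(cc1)S(=O)(=O)N=[N+]=[N-]
Why: Regitz diazo transfer onto the methylene that is activated by both the ketone and the aryl group, the standard entry to α-aryl-α-diazoketones.

Step 10
Reactants: 13 the α-aryl-α-diazoketone
Product: 15 (2R,3S)-2-[4-(benzyloxy)phenyl]-5,7-bis{[4-(benzyloxy)phenyl]methoxy}-3-{5-(benzyloxy)-2-[4-(benzyloxy)phenyl]-4-oxo-7-(triisopropylsilyloxy)-4H-chromen-8-yl}-2,3-dihydro-4H-chromen-4-one, via cis-flavanone 14 (not isolated)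
Conditions: Rh2(S-PTTL)4 [dirhodium tetrakis(N-phthaloyl-(S)-tert-leucinate)] (2 mol%), toluene, 4 Å MS, −40 → 0 °C, slow addition of 13; then DBU (0.2 equiv), 0 °C, 30 min; AcOH quench
Reagents that add atoms: none
Why: The divalent rhodium carboxylate expels N2 from 13 to give an electrophilic donor/acceptor carbenoid at C3 (acceptor: the C4 ketone; donor: the flavone C8'' aryl), which takes the hydrogen of the O–CH2 group of an ortho 4-(benzyloxy)benzyl ether in a concerted, asynchronous three-centre C–H insertion that forms the C2–C3 bond. The closest known reaction type is the chiral dirhodium-carboxylate-catalysed intramolecular insertion of aryl-diazo-carbonyl carbenoids into benzylic ether C–H bonds (2-aryl-dihydrobenzofurans) and its six-ring relative, the insertion of 2-alkoxyphenyl α-diazoketones that gives chroman-4-ones. The pyranone ring is closed in a formal 1,6-insertion mode (six-membered transition state through C3, C4, C4a, C8a, O1, C2), at carbon and not at O1. C2 is set under catalyst control, the chiral phthalimido-carboxylate pocket choosing one of the two enantiotopic benzylic hydrogens; C3 is set under thermodynamic control when DBU equilibrates the acidic C3–H of any cis isomer 14 to the diequatorial trans (2R,3S) arrangement, briefly and cold so that C2 is not opened by retro-oxa-Michael reaction. Site selectivity is needed against three alternatives and is built into the substrate: the two ortho ethers of ring A are identical so either gives 15, the para ether cannot reach the carbenoid, and O7'' carries a triisopropylsilyl group with no C–H on the atom bound to oxygen, so the otherwise favoured five-ring insertion on the flavone side is shut off. Oxonium-ylide formation at the ortho ether oxygen followed by a 1,2-benzyl shift is the remaining competitor and should be disfavoured by the stabilised carbenoid, the non-polar solvent and the low temperature.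

Step 11
Reactants: 15 the trans-flavanone silyl ether
Product: 16 (2R,3S)-2-[4-(benzyloxy)phenyl]-5,7-bis{[4-(benzyloxy)phenyl]methoxy}-3-{5-(benzyloxy)-2-[4-(benzyloxy)phenyl]-7-hydroxy-4-oxo-4H-chromen-8-yl}-2,3-dihydro-4H-chromen-4-one
Conditions: Bu4NF (1.2 equiv), AcOH (1.2 equiv), THF, 0 °C
Reagents that add atoms: none
Why: Fluoride-induced desilylation of the aryl silyl ether, buffered with acetic acid so that no free phenoxide or base can open the flavanone ring, should free the 7''-OH as the only phenol in the molecule.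

Step 12
Reactants: 16 the 7''-phenol
Product: 17 (2R,3S)-2-[4-(benzyloxy)phenyl]-5,7-bis{[4-(benzyloxy)phenyl]methoxy}-3-{5-(benzyloxy)-2-[4-(benzyloxy)phenyl]-4-oxo-7-(sulfooxy)-4H-chromen-8-yl}-2,3-dihydro-4H-chromen-4-one
Conditions: SO3·pyridine (5 equiv), pyridine, 45 °C; aq. NaHCO3 work-up
Reagents that add atoms: sulfur trioxide–pyridine complex, [O-]S(=O)(=O)[n+]1ccccc1
Why: O-Sulfonation of a phenol with the sulfur trioxide–pyridine complex; every other oxygen is etherified, so the aryl sulfate monoester can only form at O7''.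

Step 13
Reactants: 17 the protected 7''-sulfate
Product: 18 CNP0271389.1, (2R,3S)-5,7-dihydroxy-2-(4-hydroxyphenyl)-3-[5-hydroxy-2-(4-hydroxyphenyl)-4-oxo-7-(sulfooxy)-4H-chromen-8-yl]-2,3-dihydro-4H-chromen-4-one
Conditions: H2 (1 atm), Pd/C (10 wt% Pd on carbon), THF–MeOH 1:1, rt; then Dowex 50W (H+ form), MeOH–H2O, 0 °C
Reagents that add atoms: none
Why: Catalytic hydrogenolysis should cleave the three benzyl and two 4-(benzyloxy)benzyl ethers (the latter as toluene plus 4-methylphenol) while the aryl sulfate held as its salt, the flavone double bond and the cyclic C2–O1 ether survive neutral conditions at 1 atm, and neither stereocentre is touched.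

**Compound list**

1 | 2,4,6-trihydroxyacetophenone | CC(=O)c1c(O)cc(O)cc1O | starting material
2 | 4-(benzyloxy)benzyl chloride | ClCc1ccc(OCc2ccccc2)cc1 | starting material
3 | 1-(4-{[4-(benzyloxy)phenyl]methoxy}-2,6-dihydroxyphenyl)ethan-1-one | CC(=O)c1c(O)cc(OCc2ccc(OCc3ccccc3)cc2)cc1O | intermediate
4 | 1-(2,4-bis{[4-(benzyloxy)phenyl]methoxy}-6-hydroxyphenyl)ethan-1-one | CC(=O)c1c(O)cc(OCc2ccc(OCc3ccccc3)cc2)cc1OCc1ccc(OCc2ccccc2)cc1 | intermediate
5 | 1-[2,4,6-tris({[4-(benzyloxy)phenyl]methoxy})phenyl]ethan-1-one | CC(=O)c1c(OCc2ccc(OCc3ccccc3)cc2)cc(OCc2ccc(OCc3ccccc3)cc2)cc1OCc1ccc(OCc2ccccc2)cc1 | intermediate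
6 | 4-(benzyloxy)benzoyl chloride | O=C(Cl)c1ccc(OCc2ccccc2)cc1 | starting material
7 | 1-[4-(benzyloxy)phenyl]-3-(2,4,6-trihydroxyphenyl)propane-1,3-dione | O=C(CC(=O)c1c(O)cc(O)cc1O)c1ccc(OCc2ccccc2)cc1 | intermediate
8 | 2-[4-(benzyloxy)phenyl]-5,7-dihydroxy-4H-chromen-4-one | O=c1cc(-c2ccc(OCc3ccccc3)cc2)oc2cc(O)cc(O)c12 | intermediate
9 | 2-[4-(benzyloxy)phenyl]-5-hydroxy-7-(triisopropylsilyloxy)-4H-chromen-4-one | CC(C)[Si](Oc1cc(O)c2c(=O)cc(-c3ccc(OCc4ccccc4)cc3)oc2c1)(C(C)C)C(C)C | intermediate
10 | 5-(benzyloxy)-2-[4-(benzyloxy)phenyl]-7-(triisopropylsilyloxy)-4H-chromen-4-one | CC(C)[Si](Oc1cc(OCc2ccccc2)c2c(=O)cc(-c3ccc(OCc4ccccc4)cc3)oc2c1)(C(C)C)C(C)C | intermediate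
11 | 5-(benzyloxy)-2-[4-(benzyloxy)phenyl]-8-iodo-7-(triisopropylsilyloxy)-4H-chromen-4-one | CC(C)[Si](Oc1cc(OCc2ccccc2)c2c(=O)cc(-c3ccc(OCc4ccccc4)cc3)oc2c1I)(C(C)C)C(C)C | intermediate
12 | deoxybenzoin: 8-(2-aryl-2-oxoethyl)flavone, aryl = 2,4,6-tris{[4-(benzyloxy)phenyl]methoxy}phenyl | O=C(Cc1c(O[Si](C(C)C)(C(C)C)C(C)C)cc(OCc2ccccc2)c2c(=O)cc(-c3ccc(OCc4ccccc4)cc3)oc12)c1c(OCc2ccc(OCc3ccccc3)cc2)cc(OCc2ccc(OCc3ccccc3)cc2)cc1OCc1ccc(OCc2ccccc2)cc1 | intermediate
13 | α-aryl-α-diazoketone: 8-(2-aryl-1-diazo-2-oxoethyl)flavone | O=C(C(=[N+]=[N-])c1c(O[Si](C(C)C)(C(C)C)C(C)C)cc(OCc2ccccc2)c2c(=O)cc(-c3ccc(OCc4ccccc4)cc3)oc12)c1c(OCc2ccc(OCc3ccccc3)cc2)cc(OCc2ccc(OCc3ccccc3)cc2)cc1OCc1ccc(OCc2ccccc2)cc1 | intermediate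
14 | (2R,3R)-cis-flavanone, C3 epimer of 15 | O=C1c2c(OCc3ccc(OCc4ccccc4)cc3)cc(OCc3ccc(OCc4ccccc4)cc3)cc2O[C@@H](c2ccc(OCc3ccccc3)cc2)[C@H]1c1c(O[Si](C(C)C)(C(C)C)C(C)C)cc(OCc2ccccc2)c2c(=O)cc(-c3ccc(OCc4ccccc4)cc3)oc12 | intermediate
15 | (2R,3S)-trans-flavanone with 7''-O-triisopropylsilyl group | O=C1c2c(OCc3ccc(OCc4ccccc4)cc3)cc(OCc3ccc(OCc4ccccc4)cc3)cc2O[C@@H](c2ccc(OCc3ccccc3)cc2)[C@@H]1c1c(O[Si](C(C)C)(C(C)C)C(C)C)cc(OCc2ccccc2)c2c(=O)cc(-c3ccc(OCc4ccccc4)cc3)oc12 | intermediate
16 | (2R,3S)-trans-flavanone with free 7''-OH | O=C1c2c(OCc3ccc(OCc4ccccc4)cc3)cc(OCc3ccc(OCc4ccccc4)cc3)cc2O[C@@H](c2ccc(OCc3ccccc3)cc2)[C@@H]1c1c(O)cc(OCc2ccccc2)c2c(=O)cc(-c3ccc(OCc4ccccc4)cc3)oc12 | intermediate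
17 | (2R,3S)-trans-flavanone 7''-O-sulfate, all other oxygens etherified | O=C1c2c(OCc3ccc(OCc4ccccc4)cc3)cc(OCc3ccc(OCc4ccccc4)cc3)cc2O[C@@H](c2ccc(OCc3ccccc3)cc2)[C@@H]1c1c(OS(=O)(=O)O)cc(OCc2ccccc2)c2c(=O)cc(-c3ccc(OCc4ccccc4)cc3)oc12 | intermediate
18 | CNP0271389.1 | O=C1c2c(O)cc(O)cc2O[C@@H](c2ccc(O)cc2)[C@@H]1c1c(OS(=O)(=O)O)cc(O)c2c(=O)cc(-c3ccc(O)cc3)oc12 | target

**Step count and risks**

Total step count: 13. Longest linear sequence: 10 steps (steps 4 to 13, from 1 and 6).

Steps most likely to fail:

1. Step 10. What may go wrong: the carbenoid is intercepted by the lone pair of the ortho ether oxygen and the oxonium ylide undergoes a 1,2-benzyl shift to a benzofuran-3-one, or the catalyst discriminates the two enantiotopic benzylic hydrogens poorly. The fallback sets out from 12 and returns at 15, and replaces carbene insertion by oxidative C–H cleavage. Deoxybenzoin 12 is treated with DDQ (1.2 equiv), 2,6-dichloropyridine, LiClO4 and 4 Å MS in 1,2-dichloroethane at 0 °C → rt. Hydride abstraction from an ortho 4-(benzyloxy)benzyl ether gives the aryloxy-stabilised benzylic cation, which the enol of the deoxybenzoin captures at C3, closing the same C2–C3 bond (a cross-dehydrogenative ether–ketone coupling). This gives the racemic trans compound, that is 15 together with its mirror image, the (2S,3R)-flavanone F1. The two are separated by preparative chiral SFC, and 15 continues at step 11. Unproductive oxidation of the para ether is the expected cost.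

2. Step 8. What may go wrong: congestion around the di-ortho-substituted C8–I bond stalls the coupling, so that hydrodeiodination and base-induced loss of the silyl group take over. The fallback sets out from 5 and 11 and returns at 12, with the enolate delivered in neutral form. Ketone 5 is converted with LiN(SiMe3)2 and then Ac2O (THF, −78 °C) into the enol acetate 1-[2,4,6-tris({[4-(benzyloxy)phenyl]methoxy})phenyl]ethenyl acetate F2. With Bu3SnOMe this gives the tributyltin enolate in the flask, and PdCl2[P(o-tolyl)3]2 in toluene at 100 °C couples it with 11 (Migita–Kosugi ketone arylation) to give 12 without free base.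

3. Step 9. What may go wrong: deprotonation of the methylene buried between two di-ortho-substituted arenes is too slow, diazo transfer stays incomplete and DBU attacks the silyl ether. The fallback sets out from 5 and 11, returns at 13 and bypasses 12, installing the diazo group on the unhindered methyl ketone first. Claisen formylation of 5 (NaH, HCO2Et, THF) gives the hydroxymethylene ketone F3. Deformylative Regitz diazo transfer (4-acetamidobenzenesulfonyl azide, Et3N, MeCN) gives the diazomethyl ketone F4. Cross-coupling of F4 with iodide 11 under zerovalent palladium catalysis (Pd(PPh3)4, Ag2CO3, Et3N, toluene, rt), an arylation of acyldiazomethanes that keeps the diazo group, gives 13.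

Further compounds
F1 | step 10 | (2S,3R)-trans-flavanone, enantiomer of 15 | O=C1c2c(OCc3ccc(OCc4ccccc4)cc3)cc(OCc3ccc(OCc4ccccc4)cc3)cc2O[C@H](c2ccc(OCc3ccccc3)cc2)[C@H]1c1c(O[Si](C(C)C)(C(C)C)C(C)C)cc(OCc2ccccc2)c2c(=O)cc(-c3ccc(OCc4ccccc4)cc3)oc12
F2 | step 8 | 1-[2,4,6-tris({[4-(benzyloxy)phenyl]methoxy})phenyl]ethenyl acetate | CC(=O)OC(=C)c1c(OCc2ccc(OCc3ccccc3)cc2)cc(OCc2ccc(OCc3ccccc3)cc2)cc1OCc1ccc(OCc2ccccc2)cc1
F3 | step 9 | (Z)-3-hydroxy-1-[2,4,6-tris({[4-(benzyloxy)phenyl]methoxy})phenyl]prop-2-en-1-one | O=C(/C=C\O)c1c(OCc2ccc(OCc3ccccc3)cc2)cc(OCc2ccc(OCc3ccccc3)cc2)cc1OCc1ccc(OCc2ccccc2)cc1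
F4 | step 9 | 2-diazo-1-[2,4,6-tris({[4-(benzyloxy)phenyl]methoxy})phenyl]ethan-1-one | O=C(C=[N+]=[N-])c1c(OCc2ccc(OCc3ccccc3)cc2)cc(OCc2ccc(OCc3ccccc3)cc2)cc1OCc1ccc(OCc2ccccc2)cc1
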